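## Retrosynthetic overview

- Cutting the C8 vanillate ester and the C3–C4 oxirane leads to 1αH,5βH-guai-3-ene-8β,10α-diol and O-silylated vanillic acid. The C3=C4 alkene comes from a C3 ketone by reductive enol triflation and Pd/formate reduction.
- The strategy rests on this feature: the five-membered ring C1–C2–C3–C4–C5, fused through C1–C5 to the seven-membered ring C1–C10–C9–C8–C7–C6–C5, carries a methyl carbinol at C10 (next to C1) and an oxirane at C3–C4 (next to C5). This is the pattern left by a 10-hydroxyguai-4-en-3-one.
- Key disconnection: that hydroxy enone goes back to an 8β-silyloxy-eudesma-1,4-dien-3-one by the santonin-type photorearrangement in aqueous acetic acid (C1–C5 and C10–O made, C5–C10 broken).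
- The dienone comes from DDQ dehydrogenation of the 4-en-3-one, which comes from an auxiliary-controlled Robinson annulation of ethyl vinyl ketone onto a cis-4-silyloxy-5-isopropyl-2-methylcyclohexanone made from (R)-carvone (γ-hydroxylation, Mitsunobu inversion).
- Ring order: ring B (from carvone), then ring A (annulation), then both recast as the five- and seven-membered rings in one photochemical step, then the oxirane last.

Key step: step 11

Remark: the target SMILES is read as 3α,4α-epoxy-10α-hydroxy-1αH,5βH-guaian-8β-yl 4-hydroxy-3-methoxybenzoate (β = face of the C10 methyl); ketone 8 is carried as a mixture of C2 epimers because that centre becomes planar in step 8.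

## Route

Step 1
Reactants: 1 (R)-carvone
Product: 2 (R)-carvotanacetone, (5R)-2-methyl-5-isopropylcyclohex-2-en-1-one
Conditions: H2 (1 atm), RhCl(PPh3)3 (cat.), benzene, rt
Reagents that add atoms: none
Why: homogeneous hydrogenation with RhCl(PPh3)3 should saturate the unhindered 1,1-disubstituted isopropenyl alkene and leave the trisubstituted conjugated alkene, with C5 untouched.

Step 2
Reactants: 2 (R)-carvotanacetone
Product: 3 (5R)-2-methyl-5-isopropylcyclohexa-1,3-dien-1-yl acetate
Conditions: isopropenyl acetate (solvent), TsOH·H2O (cat.), reflux, acetone distilled off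
Reagents that add atoms: isopropenyl acetate, CC(=C)OC(C)=O
Why: acid-catalysed enol acetylation under equilibrating conditions should give the linear dienyl acetate by loss of the γ-hydrogen at C4 (as with steroidal 4-en-3-ones); C5 lies outside the enolisation path and keeps its configuration.

Step 3
Reactants: 3 dienyl acetate
Product: 4 (4R,5R)-4-hydroxy-2-methyl-5-isopropylcyclohex-2-en-1-one (OH trans to isopropyl)
Conditions: mCPBA, 1,4-dioxane/H2O 9:1, 0 °C to rt
Reagents that add atoms: mCPBA, OOC(=O)c1cccc(Cl)c1
Why: γ-hydroxylation of a dienol ester: the peracid should epoxidise the distal C3=C4 bond anti to the C5 isopropyl group, the oxirane opens under the push of the enol-acetate oxygen and water removes the acetyl group, which sets C4 as 4R.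

Step 4
Reactants: 4 trans-hydroxy enone
Product: 5 (4S,5R)-2-methyl-4-(4-nitrobenzoyloxy)-5-isopropylcyclohex-2-en-1-one (ester cis to isopropyl)
Conditions: 4-nitrobenzoic acid, PPh3, DIAD, THF, 0 °C to rt
Reagents that add atoms: 4-nitrobenzoic acid, OC(=O)c1ccc(cc1)[N+](=O)[O-]
Why: Mitsunobu reaction: the alkoxyphosphonium of the allylic alcohol is displaced by 4-nitrobenzoate in an SN2 fashion with inversion at C4, turning trans into cis, and elimination toward C5 lacks an anti-periplanar hydrogen.

Step 5
Reactants: 5 cis 4-nitrobenzoate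
Product: 6 (4S,5R)-4-hydroxy-2-methyl-5-isopropylcyclohex-2-en-1-one (OH cis to isopropyl)
Conditions: K2CO3 (cat.), MeOH, 0 °C
Reagents that add atoms: none
Why: carbonate-catalysed transesterification of the activated aryl ester frees the alcohol without breaking the C4–O bond, so the cis configuration is kept.

Step 6
Reactants: 6 cis-hydroxy enone
Product: 7 (4S,5R)-2-methyl-5-isopropyl-4-(triisopropylsilyloxy)cyclohex-2-en-1-one
Conditions: TIPSOTf, 2,6-lutidine, CH2Cl2, −78 to 0 °C
Reagents that add atoms: triisopropylsilyl triflate, CC(C)[Si](OS(=O)(=O)C(F)(F)F)(C(C)C)C(C)C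
Why: O-silylation of the hindered secondary alcohol with a silyl triflate; the triisopropylsilyl ether is chosen because it should withstand methoxide, DDQ, aqueous acetic acid and lithium in ammonia.

Step 7
Reactants: 7 silyloxy enone
Product: 8 (4R,5R)-2-methyl-5-isopropyl-4-(triisopropylsilyloxy)cyclohexan-1-one (C2 epimer mixture)
Conditions: H2 (1 atm), Pd/C, EtOAc, rt
Reagents that add atoms: none
Why: heterogeneous hydrogenation of the conjugated C2=C3 bond under neutral conditions should leave the allylic silyl ether intact, and the C2 configuration does not matter.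

Step 8
Reactants: 8 silyloxy ketone; 9 (R)-1-phenylethylamine; 10 ethyl vinyl ketone
Product: 13 (2R,4R,5R)-2-methyl-2-(3-oxopentyl)-5-isopropyl-4-(triisopropylsilyloxy)cyclohexan-1-one, via ketimine 11 (not isolated), via Michael adduct ketimine 12 (not isolated)
Conditions: (a) 9, TsOH (cat.), toluene, reflux, Dean–Stark; (b) 10, THF, 40 °C; (c) AcOH/H2O, rt
Reagents that add atoms: water, O
Why: chiral-imine Michael addition (first stage of the Robinson annulation): the more substituted secondary enamine tautomer adds to the enone through a chair-like aza-ene transition state on the face fixed by the (R)-auxiliary, which is also the face anti to the axial silyloxy group, so the new bond forms α and the methyl ends β (cis to isopropyl).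

Step 9
Reactants: 13 diketone
Product: 14 8β-(triisopropylsilyloxy)eudesm-4-en-3-one
Conditions: NaOMe, MeOH, rt to 50 °C
Reagents that add atoms: none
Why: intramolecular aldol condensation (second stage of the Robinson annulation, 6-enolexo-exo-trig): the ethyl-ketone enolate attacks the ring ketone and dehydration gives the tetrasubstituted C4=C5 enone, with the quaternary C10 and the remote C7 and C8 centres unaffected.

Step 10
Reactants: 14 enone
Product: 15 8β-(triisopropylsilyloxy)eudesma-1,4-dien-3-one
Conditions: DDQ, 1,4-dioxane, reflux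
Reagents that add atoms: none
Why: DDQ dehydrogenation of a 4-en-3-one under neutral conditions proceeds through the 2,4-dienol with hydride abstraction from C1 and should give the cross-conjugated 1,4-dien-3-one, while the quaternary C10 rules out aromatisation.

Step 11
Reactants: 15 dienone
Product: 16 10α-hydroxy-8β-(triisopropylsilyloxy)-1αH-guai-4-en-3-one
Conditions: hν (high-pressure Hg lamp, Pyrex filter), AcOH/H2O 2:1, N2, 20 °C, about 5 mM
Reagents that add atoms: water, O
Why: n→π* excitation and intersystem crossing let C1 bond to C5, giving a bicyclo[3.1.0] oxyallyl zwitterion that acetic acid protonates on oxygen; the C4 methyl localises the positive charge at C4, so the cyclopropane bond C5–C10 opens as water adds to C10 and the C2=C3 enol ketonises. The closest known reaction is the santonin to isophotosantonic lactone rearrangement and its 4-methyl-eudesma-1,4-dien-3-one analogues in aqueous acetic acid. The five-membered ring closes by C1–C5 bonding across the dienone (β,β-bridging), and the seven-membered ring is not closed by a new bond but arises by ring enlargement when the shared C5–C10 bond of the bicyclo[4.1.0] unit is cut. At C1, ring B can only be cis-fused to the cyclopropane, so C10 swings to the β face with its methyl endo and H1 ends α; at C10, water attacks anti to the departing C5–C10 bond, which puts OH α and keeps the methyl β, so both centres follow from the 10β-methyl centre of 15. The step needs the 5-7 hydroxy ketone to win over lumiketone and spiro products, which the C4 methyl and the protic acidic medium should secure, and irradiation is stopped at full conversion to spare the product enone.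

Step 12
Reactants: 16 hydroxy enone
Product: 17 10α-(triethylsilyloxy)-8β-(triisopropylsilyloxy)-1αH-guai-4-en-3-one
Conditions: TESOTf, 2,6-lutidine, CH2Cl2, −78 °C
Reagents that add atoms: triethylsilyl triflate, CC[Si](CC)(CC)OS(=O)(=O)C(F)(F)F
Why: silylation of the tertiary alcohol with a silyl triflate and a hindered pyridine base is faster than silyl enol ether formation at −78 °C, and it removes the only acidic proton so that the proton source in step 13 is exactly dosed.

Step 13
Reactants: 17 bis-silyl enone
Product: 19 10α-(triethylsilyloxy)-8β-(triisopropylsilyloxy)-1αH,5βH-guai-3-en-3-yl trifluoromethanesulfonate, via lithium enolate 18 (not isolated)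
Conditions: Li, NH3/THF, t-BuOH (1.0 equiv), −78 °C; isoprene; NH3 evaporated; PhNTf2, THF, −78 °C to rt
Reagents that add atoms: N-phenylbis(trifluoromethanesulfonimide), O=S(=O)(N(c1ccccc1)S(=O)(=O)C(F)(F)F)C(F)(F)F
Why: dissolving-metal (Birch-type) reduction of the enone should protonate the pyramidal C5 carbanion to give the more stable trans-fused hydroazulene (5βH anti to 1αH), as is usual for ring-fusion enones, and the regiodefined C3=C4 lithium enolate is then O-triflated (reductive enol triflation).

Step 14
Reactants: 19 enol triflate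
Product: 20 10α-(triethylsilyloxy)-8β-(triisopropylsilyloxy)-1αH,5βH-guai-3-ene
Conditions: Pd(OAc)2 (5 mol%), PPh3 (10 mol%), Et3N, HCO2H, DMF, 60 °C
Reagents that add atoms: none
Why: palladium-catalysed formate reduction of an enol triflate: zerovalent palladium inserts into the C3–O bond, formate supplies hydride with loss of CO2 and reductive elimination leaves the C3=C4 alkene in place without touching C5.

Step 15
Reactants: 20 bis-silyl alkene
Product: 21 1αH,5βH-guai-3-ene-8β,10α-diol
Conditions: TBAF (excess), THF, 50 °C
Reagents that add atoms: none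
Why: fluoride-mediated desilylation removes both the tertiary triethylsilyl and the hindered secondary triisopropylsilyl ether, and nothing else in the molecule is sensitive to fluoride or base.

Step 16
Reactants: 22 vanillic acid
Product: 24 4-(tert-butyldimethylsilyloxy)-3-methoxybenzoic acid, via bis-silyl derivative 23 (not isolated)
Conditions: TBSCl (2.5 equiv), imidazole, DMF, rt; then AcOH/THF/H2O 3:1:1, rt
Reagents that add atoms: tert-butyldimethylsilyl chloride, CC(C)(C)[Si](C)(C)Cl
Why: silylation of both acidic OH groups followed by selective hydrolysis of the labile silyl ester leaves the phenol as its silyl ether, which blocks self-esterification in step 17.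

Step 17
Reactants: 21 diol; 24 O-silyl vanillic acid
Product: 25 10α-hydroxy-1αH,5βH-guai-3-en-8β-yl 4-(tert-butyldimethylsilyloxy)-3-methoxybenzoate
Conditions: DCC, DMAP (1 equiv), CH2Cl2, rt to 35 °C
Reagents that add atoms: none
Why: Steglich esterification: the carbodiimide-activated acid is passed on by DMAP to the secondary C8 hydroxyl, the tertiary C10 hydroxyl is too hindered to acylate, and C8 keeps its configuration because its C–O bond is not broken.

Step 18
Reactants: 25 alkenyl ester
Product: 26 3α,4α-epoxy-10α-hydroxy-1αH,5βH-guaian-8β-yl 4-(tert-butyldimethylsilyloxy)-3-methoxybenzoate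
Conditions: VO(acac)2 (5 mol%), t-BuOOH (in decane), CH2Cl2, 0 °C to rt
Reagents that add atoms: tert-butyl hydroperoxide, CC(C)(C)OO
Why: hydroxyl-directed epoxidation: the C10 alcohol, bishomoallylic to C3=C4, binds the pentavalent vanadium peroxide, and because the 10β-methyl blocks the β side of that alkoxide the oxygen should be delivered to the α face, setting C3 and C4 together.

Step 19
Reactants: 26 silyl-protected epoxy ester
Product: 27 3α,4α-epoxy-10α-hydroxy-1αH,5βH-guaian-8β-yl 4-hydroxy-3-methoxybenzoate (CNP0136245.2)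
Conditions: TBAF (1.1 equiv), AcOH (1.1 equiv), THF, 0 °C
Reagents that add atoms: none
Why: fluoride cleavage of the aryl silyl ether, buffered with acetic acid so that the phenoxide is protonated at once, should leave the oxirane, the ester and the tertiary alcohol untouched.

## Compound list

1 | (R)-carvone | CC1=CC[C@H](CC1=O)C(C)=C | starting material
2 | (R)-carvotanacetone | CC1=CC[C@H](CC1=O)C(C)C | intermediate
3 | (5R)-2-methyl-5-isopropylcyclohexa-1,3-dien-1-yl acetate | CC(=O)OC1=C(C)C=C[C@@H](C(C)C)C1 | intermediate
4 | (4R,5R)-4-hydroxy-2-methyl-5-isopropylcyclohex-2-en-1-one | CC1=C[C@H](O)[C@H](CC1=O)C(C)C | intermediate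
5 | (4S,5R)-2-methyl-4-(4-nitrobenzoyloxy)-5-isopropylcyclohex-2-en-1-one | CC1=C[C@@H](OC(=O)c2ccc(cc2)[N+](=O)[O-])[C@H](CC1=O)C(C)C | intermediate
6 | (4S,5R)-4-hydroxy-2-methyl-5-isopropylcyclohex-2-en-1-one | CC1=C[C@@H](O)[C@H](CC1=O)C(C)C | intermediate
7 | (4S,5R)-2-methyl-5-isopropyl-4-(triisopropylsilyloxy)cyclohex-2-en-1-one | CC1=C[C@@H](O[Si](C(C)C)(C(C)C)C(C)C)[C@H](CC1=O)C(C)C | intermediate
8 | (4R,5R)-2-methyl-5-isopropyl-4-(triisopropylsilyloxy)cyclohexan-1-one, C2 epimer mixture | CC1C[C@@H](O[Si](C(C)C)(C(C)C)C(C)C)[C@H](CC1=O)C(C)C | intermediate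
9 | (R)-1-phenylethylamine | C[C@@H](N)c1ccccc1 | starting material
10 | ethyl vinyl ketone | CCC(=O)C=C | starting material
11 | ketimine of 8 with 9 | CC1C[C@@H](O[Si](C(C)C)(C(C)C)C(C)C)[C@H](CC1=N[C@H](C)c1ccccc1)C(C)C | intermediate
12 | Michael adduct ketimine | CCC(=O)CC[C@]1(C)C[C@@H](O[Si](C(C)C)(C(C)C)C(C)C)[C@H](CC1=N[C@H](C)c1ccccc1)C(C)C | intermediate
13 | (2R,4R,5R)-2-methyl-2-(3-oxopentyl)-5-isopropyl-4-(triisopropylsilyloxy)cyclohexan-1-one | CCC(=O)CC[C@]1(C)C[C@@H](O[Si](C(C)C)(C(C)C)C(C)C)[C@H](CC1=O)C(C)C | intermediate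
14 | 8β-(triisopropylsilyloxy)eudesm-4-en-3-one | CC(C)[Si](C(C)C)(C(C)C)O[C@@H]1C[C@@]2(C)CCC(=O)C(C)=C2C[C@@H]1C(C)C | intermediate
15 | 8β-(triisopropylsilyloxy)eudesma-1,4-dien-3-one | CC(C)[Si](C(C)C)(C(C)C)O[C@@H]1C[C@@]2(C)C=CC(=O)C(C)=C2C[C@@H]1C(C)C | intermediate
16 | 10α-hydroxy-8β-(triisopropylsilyloxy)-1αH-guai-4-en-3-one | CC(C)[Si](C(C)C)(C(C)C)O[C@@H]1C[C@@](C)(O)[C@@H]2CC(=O)C(C)=C2C[C@@H]1C(C)C | intermediate
17 | 10α-(triethylsilyloxy)-8β-(triisopropylsilyloxy)-1αH-guai-4-en-3-one | CC(C)[Si](C(C)C)(C(C)C)O[C@@H]1C[C@@](C)(O[Si](CC)(CC)CC)[C@@H]2CC(=O)C(C)=C2C[C@@H]1C(C)C | intermediate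
18 | lithium C3=C4 enolate (5βH) | CC(C)[Si](C(C)C)(C(C)C)O[C@@H]1C[C@@](C)(O[Si](CC)(CC)CC)[C@@H]2CC([O-])=C(C)[C@H]2C[C@@H]1C(C)C.[Li+] | intermediate
19 | 10α-(triethylsilyloxy)-8β-(triisopropylsilyloxy)-1αH,5βH-guai-3-en-3-yl triflate | CC(C)[Si](C(C)C)(C(C)C)O[C@@H]1C[C@@](C)(O[Si](CC)(CC)CC)[C@@H]2CC(OS(=O)(=O)C(F)(F)F)=C(C)[C@H]2C[C@@H]1C(C)C | intermediate
20 | 10α-(triethylsilyloxy)-8β-(triisopropylsilyloxy)-1αH,5βH-guai-3-ene | CC(C)[Si](C(C)C)(C(C)C)O[C@@H]1C[C@@](C)(O[Si](CC)(CC)CC)[C@@H]2CC=C(C)[C@H]2C[C@@H]1C(C)C | intermediate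
21 | 1αH,5βH-guai-3-ene-8β,10α-diol | O[C@@H]1C[C@@](C)(O)[C@@H]2CC=C(C)[C@H]2C[C@@H]1C(C)C | intermediate
22 | vanillic acid | COc1cc(C(=O)O)ccc1O | starting material
23 | tert-butyldimethylsilyl 4-(tert-butyldimethylsilyloxy)-3-methoxybenzoate | COc1cc(C(=O)O[Si](C)(C)C(C)(C)C)ccc1O[Si](C)(C)C(C)(C)C | intermediate
24 | 4-(tert-butyldimethylsilyloxy)-3-methoxybenzoic acid | COc1cc(C(=O)O)ccc1O[Si](C)(C)C(C)(C)C | intermediate
25 | 10α-hydroxy-1αH,5βH-guai-3-en-8β-yl 4-(tert-butyldimethylsilyloxy)-3-methoxybenzoate | COc1cc(C(=O)O[C@@H]2C[C@@](C)(O)[C@@H]3CC=C(C)[C@H]3C[C@@H]2C(C)C)ccc1O[Si](C)(C)C(C)(C)C | intermediate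
26 | 3α,4α-epoxy-10α-hydroxy-1αH,5βH-guaian-8β-yl 4-(tert-butyldimethylsilyloxy)-3-methoxybenzoate | COc1cc(C(=O)O[C@@H]2C[C@@](C)(O)[C@@H]3C[C@H]4O[C@@]4(C)[C@H]3C[C@@H]2C(C)C)ccc1O[Si](C)(C)C(C)(C)C | intermediate
27 | 3α,4α-epoxy-10α-hydroxy-1αH,5βH-guaian-8β-yl 4-hydroxy-3-methoxybenzoate (CNP0136245.2) | COc1cc(C(=O)O[C@@H]2C[C@@](C)(O)[C@@H]3C[C@H]4O[C@@]4(C)[C@H]3C[C@@H]2C(C)C)ccc1O | target

## Step count and risks

Total step count: 19. Longest linear sequence: 18 steps (steps 1–15 and 17–19, from (R)-carvone).

**Step 13 (C5 configuration).** Protonation of the C5 carbanion may occur on the α face, giving the cis-fused hydroazulene. Over-reduction or incomplete O-triflation of the enolate may also lower the return.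
The fallback sets out from 17 and replaces the metal–ammonia protonation by a hydroxyl-directed hydrogenation. Luche reduction (NaBH4, CeCl3·7H2O, MeOH, −78 °C) should deliver hydride to C3 from the α face, away from C10, giving 10α-(triethylsilyloxy)-8β-(triisopropylsilyloxy)-1αH-guai-4-en-3β-ol F2. Hydrogenation with [Ir(cod)(PCy3)(py)]PF6 in CH2Cl2, directed by the 3β-hydroxyl, adds H2 to the β face of C4=C5 and gives 10α-(triethylsilyloxy)-8β-(triisopropylsilyloxy)-1αH,4βH,5βH-guaian-3β-ol F3. Syn-dehydration with the Burgess reagent (methyl N-(triethylammoniumsulfonyl)carbamate, benzene, 50 °C) toward the cis hydrogen at C4 returns to the route at 20.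

**Step 18 (oxirane face).** Direction by the distant, near-equatorial C10 hydroxyl may be too weak, so that oxygen is delivered to the β face or the reaction stalls.

**Step 11 (key step).** Competing photochemical channels (lumiketone-type isomerisation, secondary photolysis of the product cyclopentenone) may take over. The lipophilic silyl ether may also convert slowly through poor solubility in the water-rich medium, and the silyl ether may be partly hydrolysed on long irradiation.
The fallback sets out from 15 and keeps the same bond changes but traps the cation with acetic acid instead of water. Irradiation in anhydrous acetic acid, in which 15 dissolves fully, should give 10α-acetoxy-8β-(triisopropylsilyloxy)-1αH-guai-4-en-3-one F1. Methanolysis of the tertiary acetate (K2CO3, MeOH, 50 °C) comes back to the route at 16.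

Further compounds
F1 | step 11 | 10α-acetoxy-8β-(triisopropylsilyloxy)-1αH-guai-4-en-3-one | CC(C)[Si](C(C)C)(C(C)C)O[C@@H]1C[C@@](C)(OC(C)=O)[C@@H]2CC(=O)C(C)=C2C[C@@H]1C(C)C
F2 | step 13 | 10α-(triethylsilyloxy)-8β-(triisopropylsilyloxy)-1αH-guai-4-en-3β-ol | CC(C)[Si](C(C)C)(C(C)C)O[C@@H]1C[C@@](C)(O[Si](CC)(CC)CC)[C@@H]2C[C@H](O)C(C)=C2C[C@@H]1C(C)C
F3 | step 13 | 10α-(triethylsilyloxy)-8β-(triisopropylsilyloxy)-1αH,4βH,5βH-guaian-3β-ol | CC(C)[Si](C(C)C)(C(C)C)O[C@@H]1C[C@@](C)(O[Si](CC)(CC)CC)[C@@H]2C[C@H](O)[C@@H](C)[C@H]2C[C@@H]1C(C)C
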